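**Plan**

- Feature: the C2=C3 bond of the chromone (ring C) is also the bond that closes the oxepine (ring D) and the enone double bond of a chalcone-like precursor, and the C4 carbonyl sits on the carbon that bears ring A. C2 can therefore be the formyl carbon of a ring B aldehyde, and C3/C4 the two carbons of a ring A aryl alkyne.
- Cuts: ring E at C8–CH= and O7–CMe2 (propargyl ether Claisen), ring C at O1–C2 (oxidative cyclisation), ring D at C2=C3 together with C4=O (alkyne–aldehyde metathesis). Then ring A–C4 (Sonogashira), the two C–CH3 bonds of the carbinol (Grignard), the O2′–CH bond (Mitsunobu) and the CH2–alkyne bond (epoxide opening).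
- Forward: side chain from methyl (S)-glycidate and trimethylsilylacetylene, ether link to the ring B phenol, carbinol, coupling to the ring A iodide; then ring D, ring C and ring E in that order.
- Stereochemistry: the single stereocentre comes from methyl (S)-glycidate, is inverted once (Mitsunobu, S to R) and is not touched again.

Key step: step 11

Remark on the chemistry: flavone numbering (O1, C2, C3, C4, ring A C5 to C8, ring B primed) is used for the late intermediates, and the thermal shift of the 7-O-propargyl ether of the chelated 5-hydroxyflavone is assumed to go to C8, as it does in related chelated xanthones and acridones.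

**Route**

Step 1
Reactants: 1 2,4-dihydroxybenzaldehyde
Product: 2 2-hydroxy-4-(triisopropylsilyloxy)benzaldehyde
Conditions: i-Pr3SiCl, imidazole, DMF, 0 °C → rt
Reagents that add atoms: chlorotriisopropylsilane, CC(C)[Si](Cl)(C(C)C)C(C)C
Why: O-silylation with a bulky chloride should go only at the 4-hydroxyl, because the 2-hydroxyl is held in a hydrogen bond to the formyl group.

Step 2
Reactants: 3 trimethylsilylacetylene; 4 methyl (S)-glycidate
Product: 6 methyl (S)-2-hydroxy-5-(trimethylsilyl)pent-4-ynoate, via lithium (trimethylsilyl)acetylide 5 (not isolated)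
Conditions: 3, n-BuLi, THF, −78 °C; BF3·OEt2; 4, −78 °C; aq. NH4Cl
Reagents that add atoms: none
Why: Yamaguchi–Hirao alkynylation, in which the BF3-activated epoxide is opened by the acetylide at the unsubstituted C3 in an SN2 step that leaves the C2 stereocentre (S) untouched, while the ester is not attacked at −78 °C.

Step 3
Reactants: 6 methyl (S)-2-hydroxy-5-(trimethylsilyl)pent-4-ynoate
Product: 7 methyl (S)-2-hydroxypent-4-ynoate
Conditions: K2CO3 (cat.), MeOH, 0 °C
Reagents that add atoms: none
Why: base-catalysed protodesilylation of the alkynyl–silicon bond is fast at 0 °C and should not disturb the α-hydroxy ester stereocentre.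

Step 4
Reactants: 2 2-hydroxy-4-(triisopropylsilyloxy)benzaldehyde; 7 methyl (S)-2-hydroxypent-4-ynoate
Product: 8 methyl (R)-2-[2-formyl-5-(triisopropylsilyloxy)phenoxy]pent-4-ynoate
Conditions: PPh3, DIAD, THF, 0 °C → rt
Reagents that add atoms: none
Why: Mitsunobu etherification of an α-hydroxy ester by an acidic phenol is an SN2 displacement of the oxyphosphonium group, so the S carbinol carbon should be inverted cleanly to the R aryl ether under neutral conditions that spare the aryl silyl ether.

Step 5
Reactants: 8 methyl (R)-2-[2-formyl-5-(triisopropylsilyloxy)phenoxy]pent-4-ynoate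
Product: 9 methyl (R)-2-[2-(dimethoxymethyl)-5-(triisopropylsilyloxy)phenoxy]pent-4-ynoate
Conditions: HC(OMe)3, PPTS (cat.), MeOH, rt
Reagents that add atoms: trimethyl orthoformate, COC(OC)OC
Why: acid-catalysed acetalisation with the orthoformate as water scavenger masks the aldehyde, so that only the ester meets the Grignard reagent in the next step.

Step 6
Reactants: 9 methyl (R)-2-[2-(dimethoxymethyl)-5-(triisopropylsilyloxy)phenoxy]pent-4-ynoate
Product: 11 (R)-2-[(2-hydroxy-2-methylhex-5-yn-3-yl)oxy]-4-(triisopropylsilyloxy)benzaldehyde, via carbinol dimethyl acetal 10 (not isolated)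
Conditions: MeMgBr (4 equiv), THF, −20 → 0 °C; then 1 M HCl, THF–H2O, 0 °C
Reagents that add atoms: methylmagnesium bromide, C[Mg]Br; water, O
Why: double Grignard addition to the ester gives the tertiary carbinol faster than the α-aryloxy ester can enolise (so the stereocentre should hold), one further equivalent is spent on the alkyne C–H, and the electron-rich benzaldehyde acetal is hydrolysed by the dilute acid of the work-up.

Step 7
Reactants: 11 (R)-2-[(2-hydroxy-2-methylhex-5-yn-3-yl)oxy]-4-(triisopropylsilyloxy)benzaldehyde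
Product: 12 (R)-2-{[2-methyl-2-(triethylsilyloxy)hex-5-yn-3-yl]oxy}-4-(triisopropylsilyloxy)benzaldehyde
Conditions: Et3SiOTf, 2,6-lutidine, CH2Cl2, −78 → 0 °C
Reagents that add atoms: triethylsilyl trifluoromethanesulfonate, CC[Si](CC)(CC)OS(=O)(=O)C(F)(F)F
Why: O-silylation with a silyl triflate reaches even a hindered tertiary alcohol and removes the only hydroxyl that could intercept the cation of the key step, and it is done before any acetal-protected ring is present.

Step 8
Reactants: 13 phloroglucinol
Product: 14 1,3,5-tris(methoxymethoxy)benzene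
Conditions: NaH, MOMCl, DMF, 0 °C → rt
Reagents that add atoms: chloromethyl methyl ether, COCCl
Why: Williamson-type O-alkylation of the phenoxide with the hard chloromethyl ether should give the tris-acetal, O-alkylation being the normal course with this electrophile.

Step 9
Reactants: 14 1,3,5-tris(methoxymethoxy)benzene
Product: 15 2-iodo-1,3,5-tris(methoxymethoxy)benzene
Conditions: N-iodosuccinimide (1.0 equiv), DMF, 0 °C
Reagents that add atoms: N-iodosuccinimide, O=C1CCC(=O)N1I
Why: electrophilic aromatic iodination of a strongly activated ring whose three free positions are equivalent, so one equivalent at 0 °C should stop at the monoiodide.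

Step 10
Reactants: 12 (R)-2-{[2-methyl-2-(triethylsilyloxy)hex-5-yn-3-yl]oxy}-4-(triisopropylsilyloxy)benzaldehyde; 15 2-iodo-1,3,5-tris(methoxymethoxy)benzene
Product: 16 (R)-2-{[2-methyl-2-(triethylsilyloxy)-6-[2,4,6-tris(methoxymethoxy)phenyl]hex-5-yn-3-yl]oxy}-4-(triisopropylsilyloxy)benzaldehyde
Conditions: PdCl2(PPh3)2 (5 mol%), CuI (5 mol%), Et3N, DMF, 60 °C, degassed
Reagents that add atoms: none
Why: Sonogashira coupling of a terminal alkyne with an aryl iodide, run warm because the iodide is electron-rich and flanked by two alkoxy groups; the aldehyde, the acetals and both silyl ethers are inert to the amine.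

Step 11
Reactants: 16 (R)-2-{[2-methyl-2-(triethylsilyloxy)-6-[2,4,6-tris(methoxymethoxy)phenyl]hex-5-yn-3-yl]oxy}-4-(triisopropylsilyloxy)benzaldehyde
Product: 18 {(2R)-2-[2-(triethylsilyloxy)propan-2-yl]-8-(triisopropylsilyloxy)-2,3-dihydro-1-benzoxepin-4-yl}[2,4,6-tris(methoxymethoxy)phenyl]methanone, via fused oxetene 17 (not isolated)
Conditions: FeCl3 (15 mol%, anhydrous), MeCN, 4 Å MS, rt → 60 °C
Reagents that add atoms: none
Why: FeCl3 binds the formyl oxygen, the alkyne carbon on the tether side (future C3) bonds to the formyl carbon (future C2) and the positive charge that builds up on the other alkyne carbon (future C4) is taken up by the tris(alkoxy)phenyl ring; the iron alkoxide then closes onto that carbon to give oxetene 17, whose four-electron ring opening leaves the C2=C3 double bond and the oxygen on C4 (alkyne–carbonyl metathesis). The closest known reaction type is the FeCl3-catalysed intramolecular alkyne–aldehyde metathesis of 2-(alkynyloxy)benzaldehydes, which gives 3-acyl-2H-chromenes from propargyl ethers and 4-acyl-2,3-dihydro-1-benzoxepines from homopropargyl ethers such as 16. Ring D closes in the C–C bond-forming event as a 7-exo-dig attack of the alkyne on the activated carbonyl, and the four-membered ring of 17 is only transient. No stereocentre is made: the sp3 carbon of 17 becomes sp2 again, the geometry of the new double bond is fixed by the ring, and the R centre next to the ether oxygen is a spectator. The selectivity needed is regiochemical (which alkyne carbon meets the formyl carbon); the three-atom tether allows the seven-membered closure while the reverse mode would need an eight-membered ring and an unstabilised alkyl-substituted vinyl cation, and the electron-rich ring A polarises the alkyne in the same sense. An oxophilic catalyst is chosen over a π-acid so that an ortho acetal oxygen does not add to the alkyne, and the tertiary alcohol is silylated so that it cannot capture the cation.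

Step 12
Reactants: 18 {(2R)-2-[2-(triethylsilyloxy)propan-2-yl]-8-(triisopropylsilyloxy)-2,3-dihydro-1-benzoxepin-4-yl}[2,4,6-tris(methoxymethoxy)phenyl]methanone
Product: 19 [(2R)-2-(2-hydroxypropan-2-yl)-8-(triisopropylsilyloxy)-2,3-dihydro-1-benzoxepin-4-yl](2,4,6-trihydroxyphenyl)methanone
Conditions: 3 M HCl (aq.), MeOH–THF, 40 °C
Reagents that add atoms: none
Why: acid-catalysed methanolysis (acetal cleavage) should remove the three methoxymethyl groups and the acid-labile tertiary triethylsilyl ether together, while the hindered and weakly basic phenolic triisopropylsilyl ether is expected to survive; any flavanone formed here by oxa-Michael addition is the intermediate of the next step.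

Step 13
Reactants: 19 [(2R)-2-(2-hydroxypropan-2-yl)-8-(triisopropylsilyloxy)-2,3-dihydro-1-benzoxepin-4-yl](2,4,6-trihydroxyphenyl)methanone
Product: 21 5,7-dihydroxy-4′-(triisopropylsilyloxy)flavone bridged from C3 to O2′ by CH2–(R)-CH[C(CH3)2OH] (ring D), via flavanone 20 (not isolated)
Conditions: I2 (10 mol%), DMSO, 110 °C
Reagents that add atoms: none
Why: iodine–DMSO oxidative cyclisation of a 2′-hydroxychalcone-type enone, in which either of the two equivalent ortho hydroxyls of ring A adds to the benzylic β-carbon (6-endo oxa-Michael addition, ring C) to give flavanone 20, iodination of its enol at C3 and loss of HI give the chromone, and DMSO returns iodide to iodine; the symmetry of ring A makes the outcome unambiguous.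

Step 14
Reactants: 21 5,7-dihydroxy-4′-(triisopropylsilyloxy)flavone bridged from C3 to O2′ by CH2–(R)-CH[C(CH3)2OH] (ring D); 22 3-chloro-3-methylbut-1-yne
Product: 23 7-O-(2-methylbut-3-yn-2-yl) ether of 21
Conditions: DBU (1.1 equiv), CuCl2 (cat.), anhydrous MeCN, 0 °C
Reagents that add atoms: none
Why: copper-catalysed O-propargylation of a phenol with a tertiary propargyl chloride should take place at the 7-hydroxyl, the most acidic and the only unchelated phenol, since the 5-hydroxyl is locked to the C4 carbonyl, the tertiary alcohol is not acidic enough and ring B is still silylated.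

Step 15
Reactants: 23 7-O-(2-methylbut-3-yn-2-yl) ether of 21
Product: 25 5-hydroxy-4′-(triisopropylsilyloxy) flavone bridged as in 21 that carries a 2,2-dimethyl-2H-pyran (ring E) fused at O7 and C8, via 8-allenyl-7-hydroxyflavone 24 (not isolated)
Conditions: PhNEt2, 160 °C, argon
Reagents that add atoms: none
Why: aryl propargyl ether Claisen rearrangement, enolisation to allenyl phenol 24, 1,5-hydrogen shift and oxa-6π electrocyclisation give the 2,2-dimethylchromene, and migration to C8 is expected over C6 because the pyrone oxygen gives the C7–C8 bond the higher double-bond character, as seen in the angular pyrans obtained from 1-hydroxy-3-propargyloxy xanthones and acridones.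

Step 16
Reactants: 25 5-hydroxy-4′-(triisopropylsilyloxy) flavone bridged as in 21 that carries a 2,2-dimethyl-2H-pyran (ring E) fused at O7 and C8
Product: 26 target CNP0329736.1, the (R)-5,4′-dihydroxy flavone with ring D (C3–CH2–CH[C(CH3)2OH]–O2′) and ring E (2,2-dimethyl-2H-pyran at O7/C8)
Conditions: Bu4NF, AcOH, THF, 0 °C
Reagents that add atoms: none
Why: fluoride desilylation of the aryl silyl ether at 0 °C, buffered with acetic acid, should leave the chromene, the tertiary alcohol and the stereocentre untouched.

**Compound list**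

1 | 2,4-dihydroxybenzaldehyde | O=Cc1ccc(O)cc1O | starting material
2 | 2-hydroxy-4-(triisopropylsilyloxy)benzaldehyde | O=Cc1ccc(O[Si](C(C)C)(C(C)C)C(C)C)cc1O | intermediate
3 | trimethylsilylacetylene | C#C[Si](C)(C)C | starting material
4 | methyl (S)-glycidate [methyl (2S)-oxirane-2-carboxylate] | COC(=O)[C@@H]1CO1 | starting material
5 | lithium (trimethylsilyl)acetylide | [Li]C#C[Si](C)(C)C | intermediate
6 | methyl (S)-2-hydroxy-5-(trimethylsilyl)pent-4-ynoate | COC(=O)[C@@H](O)CC#C[Si](C)(C)C | intermediate
7 | methyl (S)-2-hydroxypent-4-ynoate | COC(=O)[C@@H](O)CC#C | intermediate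
8 | methyl (R)-2-[2-formyl-5-(triisopropylsilyloxy)phenoxy]pent-4-ynoate | O=Cc1ccc(O[Si](C(C)C)(C(C)C)C(C)C)cc1O[C@@H](C(=O)OC)CC#C | intermediate
9 | methyl (R)-2-[2-(dimethoxymethyl)-5-(triisopropylsilyloxy)phenoxy]pent-4-ynoate | COC(OC)c1ccc(O[Si](C(C)C)(C(C)C)C(C)C)cc1O[C@@H](C(=O)OC)CC#C | intermediate
10 | (R)-3-[2-(dimethoxymethyl)-5-(triisopropylsilyloxy)phenoxy]-2-methylhex-5-yn-2-ol | COC(OC)c1ccc(O[Si](C(C)C)(C(C)C)C(C)C)cc1O[C@@H](C(C)(C)O)CC#C | intermediate
11 | (R)-2-[(2-hydroxy-2-methylhex-5-yn-3-yl)oxy]-4-(triisopropylsilyloxy)benzaldehyde | O=Cc1ccc(O[Si](C(C)C)(C(C)C)C(C)C)cc1O[C@@H](C(C)(C)O)CC#C | intermediate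
12 | (R)-2-{[2-methyl-2-(triethylsilyloxy)hex-5-yn-3-yl]oxy}-4-(triisopropylsilyloxy)benzaldehyde | O=Cc1ccc(O[Si](C(C)C)(C(C)C)C(C)C)cc1O[C@@H](C(C)(C)O[Si](CC)(CC)CC)CC#C | intermediate
13 | phloroglucinol (benzene-1,3,5-triol) | Oc1cc(O)cc(O)c1 | starting material
14 | 1,3,5-tris(methoxymethoxy)benzene | COCOc1cc(OCOC)cc(OCOC)c1 | intermediate
15 | 2-iodo-1,3,5-tris(methoxymethoxy)benzene | COCOc1cc(OCOC)c(I)c(OCOC)c1 | intermediate
16 | (R)-2-{[2-methyl-2-(triethylsilyloxy)-6-[2,4,6-tris(methoxymethoxy)phenyl]hex-5-yn-3-yl]oxy}-4-(triisopropylsilyloxy)benzaldehyde | O=Cc1ccc(O[Si](C(C)C)(C(C)C)C(C)C)cc1O[C@@H](C(C)(C)O[Si](CC)(CC)CC)CC#Cc1c(OCOC)cc(OCOC)cc1OCOC | intermediate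
17 | oxetene: 2H-oxete fused to the oxepine across the former formyl carbon and the tether-side alkyne carbon, with the tris(methoxymethoxy)phenyl group on the oxygen-bearing sp2 carbon (R at the ether carbon, sp3 oxetene carbon undefined) | COCOc1cc(OCOC)cc(OCOC)c1C1=C2C[C@H](C(C)(C)O[Si](CC)(CC)CC)Oc3cc(O[Si](C(C)C)(C(C)C)C(C)C)ccc3C2O1 | intermediate
18 | {(2R)-2-[2-(triethylsilyloxy)propan-2-yl]-8-(triisopropylsilyloxy)-2,3-dihydro-1-benzoxepin-4-yl}[2,4,6-tris(methoxymethoxy)phenyl]methanone | O=C(c1c(OCOC)cc(OCOC)cc1OCOC)C1=Cc2ccc(O[Si](C(C)C)(C(C)C)C(C)C)cc2O[C@@H](C(C)(C)O[Si](CC)(CC)CC)C1 | intermediate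
19 | [(2R)-2-(2-hydroxypropan-2-yl)-8-(triisopropylsilyloxy)-2,3-dihydro-1-benzoxepin-4-yl](2,4,6-trihydroxyphenyl)methanone | O=C(c1c(O)cc(O)cc1O)C1=Cc2ccc(O[Si](C(C)C)(C(C)C)C(C)C)cc2O[C@@H](C(C)(C)O)C1 | intermediate
20 | flavanone: 2,3-dihydro form of 21 (R at the ring D carbinol-bearing carbon, C2 and C3 undefined) | Oc1cc(O)c2C(=O)C3C[C@H](C(C)(C)O)Oc4cc(O[Si](C(C)C)(C(C)C)C(C)C)ccc4C3Oc2c1 | intermediate
21 | 5,7-dihydroxy-4′-(triisopropylsilyloxy)flavone bridged from C3 to O2′ by CH2–(R)-CH[C(CH3)2OH] (ring D) | Oc1cc(O)c2c(=O)c3c(oc2c1)-c1ccc(O[Si](C(C)C)(C(C)C)C(C)C)cc1O[C@@H](C(C)(C)O)C3 | intermediate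
22 | 3-chloro-3-methylbut-1-yne | C#CC(C)(C)Cl | starting material
23 | 7-O-(2-methylbut-3-yn-2-yl) ether of 21 | C#CC(C)(C)Oc1cc(O)c2c(=O)c3c(oc2c1)-c1ccc(O[Si](C(C)C)(C(C)C)C(C)C)cc1O[C@@H](C(C)(C)O)C3 | intermediate
24 | 8-(3-methylbuta-1,2-dien-1-yl)-5,7-dihydroxy analogue of 21 (allenyl phenol) | CC(C)=C=Cc1c(O)cc(O)c2c(=O)c3c(oc12)-c1ccc(O[Si](C(C)C)(C(C)C)C(C)C)cc1O[C@@H](C(C)(C)O)C3 | intermediate
25 | 5-hydroxy-4′-(triisopropylsilyloxy) flavone with ring D as in 21 and a 2,2-dimethyl-2H-pyran (ring E) fused at O7 and C8 | CC1(C)C=Cc2c(cc(O)c3c(=O)c4c(oc23)-c2ccc(O[Si](C(C)C)(C(C)C)C(C)C)cc2O[C@@H](C(C)(C)O)C4)O1 | intermediate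
26 | CNP0329736.1: (R)-5,4′-dihydroxy flavone with ring D (C3–CH2–CH[C(CH3)2OH]–O2′) and ring E (2,2-dimethyl-2H-pyran at O7/C8) | CC1(C)C=Cc2c(cc(O)c3c(=O)c4c(oc23)-c2ccc(O)cc2O[C@@H](C(C)(C)O)C4)O1 | target

**Step count and risks**

Total: 16 steps. Longest linear sequence: 13 steps (steps 2 to 7, then 10 to 16).

Steps most likely to fail:

1. Step 11. The Lewis acid may strip acetal or silyl groups before ring closure, adventitious water may hydrate the very electron-rich alkyne instead of letting it attack the aldehyde, or the chelating product may shut the catalyst down. The fallback sets out from 16 and makes the same bonds in two known operations. Gold-catalysed hydration [(Ph3P)AuNTf2, wet dioxane, 50 °C] should place the carbonyl on the carbon next to ring A and give (R)-2-{[2-methyl-6-oxo-2-(triethylsilyloxy)-6-[2,4,6-tris(methoxymethoxy)phenyl]hexan-3-yl]oxy}-4-(triisopropylsilyloxy)benzaldehyde F1. Amine-mediated intramolecular aldol condensation of its only enolisable methylene with the aldehyde (pyrrolidine, AcOH, toluene, 60 °C) then closes ring D and returns to the route at 18.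

2. Step 15. The sigmatropic shift may leak to C6, driven by the hydrogen bond of the 5-hydroxyl to the carbonyl, and give the linear pyran. The fallback sets out from 23. Acetylation of the chelated phenol (Ac2O, pyridine, 50 °C) gives the 5-O-acetate of 23 F2, in which the hydrogen bond and with it any bias towards C6 is gone. Heating as in step 15 should then give the 5-O-acetate of 25 F3, and brief methanolysis (K2CO3, MeOH, 0 °C) of the labile peri-acetate returns to the route at 25.

3. Step 13. Hot DMSO that contains HI may cleave the aryl silyl ether or dehydrate the tertiary alcohol, and iodine may substitute ring A. The fallback sets out from 19 and separates ring closure from oxidation. Buffered oxa-Michael cyclisation (NaOAc, EtOH, 78 °C) gives flavanone 20, isolated in this variant, and dehydrogenation with DDQ in dioxane at 80 °C returns to the route at 21. This detour makes no compound outside the list (entry F0).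

**Further compounds**

F1 | step 11 | (R)-2-{[2-methyl-6-oxo-2-(triethylsilyloxy)-6-[2,4,6-tris(methoxymethoxy)phenyl]hexan-3-yl]oxy}-4-(triisopropylsilyloxy)benzaldehyde | O=Cc1ccc(O[Si](C(C)C)(C(C)C)C(C)C)cc1O[C@@H](C(C)(C)O[Si](CC)(CC)CC)CCC(=O)c1c(OCOC)cc(OCOC)cc1OCOC
F2 | step 15 | 5-O-acetate of 23 | C#CC(C)(C)Oc1cc(OC(C)=O)c2c(=O)c3c(oc2c1)-c1ccc(O[Si](C(C)C)(C(C)C)C(C)C)cc1O[C@@H](C(C)(C)O)C3
F3 | step 15 | 5-O-acetate of 25 | CC1(C)C=Cc2c(cc(OC(C)=O)c3c(=O)c4c(oc23)-c2ccc(O[Si](C(C)C)(C(C)C)C(C)C)cc2O[C@@H](C(C)(C)O)C4)O1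
F0 | step 13 | none | none
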